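6 questions stand on this flask, and this reckoning carries one quantity through them: the target-making rate w, the sum c(target) + c(side product) divided by the time.

all flasks: free catalyst 50 µM
- violet: starting material 0.10 M; second substrate 0.20 M; solid reagent 0.18 M; temperature 75 °C; run made earlier
- red: starting material 0.067 M; second substrate 0.20 M; solid reagent 0.18 M; temperature 86 °C; run made earlier
- blue: starting material 0.15 M; second substrate 0.20 M; solid reagent 0.18 M; temperature 75 °C; run made earlier
- dawn: starting material 0.10 M; second substrate 0.200 M; solid reagent 0.180 M; temperature 80 °C; everything together at the start; time 20 h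
- dusk: starting material 0.10 M; second substrate 0.200 M; solid reagent 0.180 M; everything together at the start at 40 °C, warmed to 80 °C at 8.0 h; time 20 h
- spring: starting material 0.10 M; second substrate 0.200 M (fed, over 8.0 h); solid reagent 0.180 M; the addition at 40 °C, then warmed to 80 °C; the feed brings no volume worth counting; time 20 h
- midnight: starting material 0.10 M; second substrate 0.200 M (in portions, 5, over 8.0 h); solid reagent 0.180 M; temperature 80 °C; first portion at the start, last at 8.0 h; time 20 h
- autumn: starting material 0.10 M (fed, over 8.0 h); second substrate 0.200 M; solid reagent 0.180 M; temperature 80 °C; all else is in the flask from the start; the feed brings no volume worth counting; time 20 h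

| run | time / h | side product / % | target / % |
|---|---|---|---|
| violet | 1.00 | 1 | 0 |
| violet | 2.00 | 5 | 6 |
| violet | 3.00 | 11 | 6 |
| violet | 6.00 | 19 | 12 |
| violet | 12.0 | 47 | 16 |
| red | 3.00 | 19 | 9 |
| red | 6.00 | 42 | 15 |
| red | 10.0 | 61 | 25 |
| red | 12.0 | 68 | 20 |
| red | 15.0 | 73 | 19 |
| blue | 3.00 | 6 | 3 |
| blue | 6.00 | 23 | 5 |
| blue | 10.0 | 42 | 9 |
| blue | 12.0 | 49 | 7 |
| blue | 15.0 | 60 | 10 |

(scatter of a reading: 2 percentage points)

- percentages count the starting material that a species holds: one side product counts as two
- solid, in amounts per volume of the solution: solid reagent
- what may be going on: starting material + free catalyst <-> catalyst intermediate A; partner + catalyst intermediate A -> free catalyst + target; second substrate + free catalyst <-> catalyst intermediate B; partner + catalyst intermediate B -> free catalyst + second product; starting material + target -> side product; solid reagent <-> partner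
- at the start none of the solid reagent is in solution

- the flask with the highest amount of side product, in percent of the starting material charged ("all alike" if they lie within 1.5 percentage points) (dawn / dusk / spring / midnight / autumn / all alike)
- final side product, as a percentage of the starting material charged, in dawn
- final side product, as a percentage of the starting material charged, in dusk
- final side product, as a percentage of the starting material charged, in spring
- final side product, as a percentage of the starting material charged, in midnight
- final side product, as a percentage of the starting material charged, in autumn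

Each side product holds one target and one further starting material, so c(side product) is half its percentage of the charge. At its last reading, violet gives w = 3.29 mM h⁻¹. At the same time, blue gives 3.94 mM h⁻¹. A charge 1.50 times larger thus raises w by a factor of only 1.20, a read order in starting material of 0.442. Red, hotter by 11.0 K and with a smaller charge, reads 4.02 mM h⁻¹ at 6.00 h, so this reckoning carries the mean, 3.61 mM h⁻¹, to 80 °C unchanged. Violet, blue and red stand at 0.18 M of solid reagent, so w holds for that charge.

The charge clock, the time in which w makes target for half the charge, is 13.8 h. Hours at 40 °C count as none here, which leaves dusk and spring 12.0 h hot, and autumn is taken at its mean arrival.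

| Flask | Hot hours / clock |
|---|---|
| dawn, midnight | 1.45 |
| autumn | 1.16 |
| dusk, spring | 0.870 |

For dusk, with 12.0 h hot, target plus half the side product should reach 43.4% of the charge. With target standing at violet's 16%, side product would be 54.8%.

The forecast gave 78%, 57%, 60%, 79% and 73% for dawn, dusk, spring, midnight and autumn, with midnight highest, holding that “Dusk and spring effectively lose the 8 cold hours”.

The simulation gives 76.4%, 63.6%, 64.3%, 78.2% and 68.7% in that order, with midnight highest.

    starting material + free catalyst ⇌ catalyst intermediate A (K = 6.90 M⁻¹, k = 3.50 M⁻¹ s⁻¹, Ea = 40.0 kJ mol⁻¹, ΔH = 6.00 kJ mol⁻¹)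
    partner + catalyst intermediate A → free catalyst + target (k = 1.90 M⁻¹ s⁻¹, Ea = 48.0 kJ mol⁻¹)
    second substrate + free catalyst ⇌ catalyst intermediate B (K = 2.00 M⁻¹, k = 3.10 M⁻¹ s⁻¹, Ea = 48.0 kJ mol⁻¹, ΔH = −75.0 kJ mol⁻¹)
    partner + catalyst intermediate B → free catalyst + second product (k = 7.80 M⁻¹ s⁻¹, Ea = 64.0 kJ mol⁻¹)
    starting material + target → side product (k = 0.00130 M⁻¹ s⁻¹, Ea = 75.0 kJ mol⁻¹)
    solid reagent ⇌ partner, rate k6*(cs6 - [partner]) while solid is left; crystals form when [partner] > cs6 (solubility = 0.0690 M, k = 4.00 × 10⁻⁴ s⁻¹)
    (constants at 80 °C)

In dusk, counting the cold hours as giving none, target formed at a mean of 3.60 mM h⁻¹ over the hot hours, and target plus half the side product stood at 43.2% of the charge at 20.0 h, with target at 11.4% and solid reagent at 0%. In the flask like midnight but with 0.045 M of solid reagent, the mean over 20 h was 1.02 mM h⁻¹ against midnight's 2.55 mM h⁻¹, and it ended with partner at 9.20 × 10⁻⁵ M, starting material at 59.4% and side product at 40.3%.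

(The earlier runs and the new flask are calculated for an exercise; noise was put on by code.)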